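**Strategy.** Ruixianglangdusu B is cut at C-3/C-3'' into two (2S)-flavanones, and ring C of each is closed between C-2 and C-3. The feature used is that C-2 carries O-1 and the 4-methoxyphenyl ring B, so C-2 plus ring B is a 4-methoxybenzyl ether of the ring A phenol. An aryl diazomethyl ketone bearing ortho 4-methoxybenzyl ethers should therefore give the flavanone in one enantioselective dirhodium carbenoid C–H insertion: the carbene carbon becomes C-3, the benzylic carbon C-2. The two monomers are then joined through a silicon tether by oxidative enol coupling, which copies the presumed biosynthesis and sets C-3 and C-3'' trans to the aryl groups.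

Key step: step 4

Numbering used below: unit 1 is the 5,7-dihydroxyflavanone half (O-1, C-2, C-3, C-4, rings A, B, C); unit 2 is the 5-hydroxy-7-methoxyflavanone half (primed locants C-2'', C-3'').

The catalyst Rh2(PTTL)4, dirhodium tetrakis[N-phthaloyl-tert-leucinate], is used as the enantiomer that delivers the 2S products; its sense of induction is to be established in the first run.

Step 1
Reactants: 1 1-(2,4,6-trihydroxyphenyl)ethanone; 2 4-methoxybenzyl chloride
Product: 3 1-[2-hydroxy-4,6-bis(4-methoxybenzyloxy)phenyl]ethanone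
Conditions: 2 (2.1 equiv), K2CO3, acetone, reflux
Reagents that add atoms: none
Why: Williamson ether synthesis under mild conditions, in which the free 4-hydroxyl and one ortho hydroxyl are alkylated while the last phenol, held in a hydrogen bond to the ketone, stays free; the gentle conditions should also limit C-benzylation of the electron-rich ring.

Step 2
Reactants: 3 1-[2-hydroxy-4,6-bis(4-methoxybenzyloxy)phenyl]ethanone; 2 4-methoxybenzyl chloride
Product: 4 1-[2,4,6-tris(4-methoxybenzyloxy)phenyl]ethanone
Conditions: 2 (1.3 equiv), K2CO3, NaI (cat.), DMF, 70 °C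
Reagents that add atoms: none
Why: Williamson ether synthesis under forcing conditions (dipolar aprotic solvent, iodide catalysis, heating), which should alkylate the remaining chelated phenol on oxygen.

Step 3
Reactants: 4 1-[2,4,6-tris(4-methoxybenzyloxy)phenyl]ethanone
Product: 6 2-diazo-1-[2,4,6-tris(4-methoxybenzyloxy)phenyl]ethanone, via trifluoroacetyl diketone 5 (not isolated)
Conditions: LiN(SiMe3)2, THF, −78 °C; CF3CO2CH2CF3; aq NH4Cl work-up; then p-ABSA, Et3N, H2O, MeCN, rt
Reagents that add atoms: 4-acetamidobenzenesulfonyl azide (p-ABSA), CC(=O)Nc1ccc(cc1)S(=O)(=O)N=[N+]=[N-] (both diazo nitrogens of 6); 2,2,2-trifluoroethyl trifluoroacetate, O=C(OCC(F)(F)F)C(F)(F)F (trifluoroacetyl group of 5 only)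
Why: Detrifluoroacetylative Regitz diazo transfer, in which the lithium enolate of the methyl ketone (the only enolizable site) is C-acylated to diketone 5, whose activated methylene takes the diazo group from the sulfonyl azide with loss of the trifluoroacetyl group.

Step 4
Reactants: 6 2-diazo-1-[2,4,6-tris(4-methoxybenzyloxy)phenyl]ethanone
Product: 7 (2S)-5,7-bis(4-methoxybenzyloxy)-2-(4-methoxyphenyl)chroman-4-one
Conditions: Rh2(PTTL)4 (1 mol %, antipode giving the 2S product), 4 Å molecular sieves, toluene, 0 °C, slow addition of 6; then recrystallization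
Reagents that add atoms: none
Why: The dirhodium catalyst releases N2 from 6 to give an electrophilic acyl carbenoid whose carbon (the future C-3) inserts, through a concerted three-centre transition state with hydride-transfer character, into a benzylic C–H bond of an ortho 4-methoxybenzyl ether (the future C-2), so that this ether becomes C-2 and ring B. The closest known reaction type is the dirhodium carboxylate catalysed intramolecular C–H insertion of ortho-alkoxyaryl α-diazoketones next to the ether oxygen, which gives chroman-4-ones, also with chiral carboxylate ligands. Ring C closes in the six-membered (1,6) insertion mode through C-4, C-4a, C-8a and O-1; no five-membered C–H insertion is possible because the fifth atom is the ether oxygen. The only new stereocentre, C-2, is set by the chiral carboxylate ligands, which choose between the two enantiotopic benzylic hydrogens; recrystallization, and later the union of two 2S monomers (which turns residual 2R material into separable diastereomers), should raise the purity further. The step needs C–H insertion to win over oxonium ylide formation followed by [1,2]-shift of the benzyl group and over attack on an arene: the ether oxygen is a weak donor because it is conjugated with the acylated ring A, the C–H bond is doubly activated by oxygen and by the 4-methoxyphenyl group, and a rhodium carboxylate rather than a copper catalyst is used. The two ortho ethers are equivalent and give the same product (the one that does not react stays as the protecting group of O-5), and the para ether is out of reach.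

Step 5
Reactants: 8 1-(2,6-dihydroxy-4-methoxyphenyl)ethanone; 2 4-methoxybenzyl chloride
Product: 9 1-[4-methoxy-2,6-bis(4-methoxybenzyloxy)phenyl]ethanone
Conditions: 2 (2.4 equiv), K2CO3, NaI (cat.), DMF, 70 °C
Reagents that add atoms: none
Why: Williamson ether synthesis of both ortho phenols under the forcing conditions of step 2.

Step 6
Reactants: 9 1-[4-methoxy-2,6-bis(4-methoxybenzyloxy)phenyl]ethanone
Product: 11 2-diazo-1-[4-methoxy-2,6-bis(4-methoxybenzyloxy)phenyl]ethanone, via trifluoroacetyl diketone 10 (not isolated)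
Conditions: LiN(SiMe3)2, THF, −78 °C; CF3CO2CH2CF3; aq NH4Cl work-up; then p-ABSA, Et3N, H2O, MeCN, rt
Reagents that add atoms: 4-acetamidobenzenesulfonyl azide (p-ABSA), CC(=O)Nc1ccc(cc1)S(=O)(=O)N=[N+]=[N-] (both diazo nitrogens of 11); 2,2,2-trifluoroethyl trifluoroacetate, O=C(OCC(F)(F)F)C(F)(F)F (trifluoroacetyl group of 10 only)
Why: Detrifluoroacetylative Regitz diazo transfer as in step 3, through the trifluoroacetyl diketone 10.

Step 7
Reactants: 11 2-diazo-1-[4-methoxy-2,6-bis(4-methoxybenzyloxy)phenyl]ethanone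
Product: 12 (2S)-7-methoxy-5-(4-methoxybenzyloxy)-2-(4-methoxyphenyl)chroman-4-one
Conditions: Rh2(PTTL)4 (1 mol %, antipode giving the 2S product), 4 Å molecular sieves, toluene, 0 °C, slow addition of 11; then recrystallization
Reagents that add atoms: none
Why: The same enantioselective dirhodium carbenoid 1,6 C–H insertion as in step 4 closes ring C of unit 2 between C-3'' and C-2'', with C-2'' set as S by the same catalyst and either of the two equivalent ortho ethers leading to the same product.

Step 8
Reactants: 12 (2S)-7-methoxy-5-(4-methoxybenzyloxy)-2-(4-methoxyphenyl)chroman-4-one; 7 (2S)-5,7-bis(4-methoxybenzyloxy)-2-(4-methoxyphenyl)chroman-4-one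
Product: 14 [(2S)-5,7-bis(4-methoxybenzyloxy)-2-(4-methoxyphenyl)-2H-chromen-4-yl]oxy-[(2S)-7-methoxy-5-(4-methoxybenzyloxy)-2-(4-methoxyphenyl)-2H-chromen-4-yl]oxy-di(propan-2-yl)silane, via silyl triflate enol ether 13 (not isolated)
Conditions: 12, iPr2Si(OTf)2 (1.0 equiv), Et3N, CH2Cl2, −78 °C; then 7, Et3N, −78 °C to rt; aq NaHCO3 work-up
Reagents that add atoms: diisopropylsilyl bis(trifluoromethanesulfonate), CC(C)[Si](OS(=O)(=O)C(F)(F)F)(OS(=O)(=O)C(F)(F)F)C(C)C
Why: Soft enolization with a silyl triflate and an amine, in which the first Si–OTf bond converts 12 into the enol ether 13 and the less reactive second one then does the same with 7, so that two different enols are tied to one silicon without a free enolate that could expel the ring oxygen, and C-2 and C-2'' are not touched.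

Step 9
Reactants: 14 the mixed diisopropylsilyl bis-enol ether of 7 and 12
Product: 15 (2S,3R)-5,7-bis(4-methoxybenzyloxy)-3-[(2S,3R)-7-methoxy-5-(4-methoxybenzyloxy)-2-(4-methoxyphenyl)-4-oxochroman-3-yl]-2-(4-methoxyphenyl)chroman-4-one
Conditions: (NH4)2Ce(NO3)6 (2.2 equiv), NaHCO3, MeCN/EtCN, −20 °C
Reagents that add atoms: none
Why: Oxidative coupling of a silyl bis-enol ether, in which one-electron oxidation by tetravalent cerium gives an enol ether radical cation that adds to the second enol ether within the seven-membered silicon-tethered array (cross-coupling only), and second oxidation and loss of silicon give the 1,4-diketone; C-3 and C-3'' are each set by attack anti to the neighbouring C-2 aryl group, which is also the more stable diequatorial trans arrangement, so that two 2S monomers should give the (2S,3R,2''S,3''R) isomer.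

Step 10
Reactants: 15 the tris(4-methoxybenzyl) ether of the target
Product: 16 Ruixianglangdusu B, (2S,3R)-5,7-dihydroxy-3-[(2S,3R)-5-hydroxy-7-methoxy-2-(4-methoxyphenyl)-4-oxochroman-3-yl]-2-(4-methoxyphenyl)chroman-4-one
Conditions: H2 (1 atm), Pd/C, EtOAc/MeOH, rt
Reagents that add atoms: none
Why: Hydrogenolysis of the three aryl 4-methoxybenzyl ethers under neutral conditions, which should leave the methyl ethers, the ketones, the epimerizable C-3 and C-3'' and the acid-sensitive C-2 and C-2'' unchanged.

**Compound list**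

1 | 1-(2,4,6-trihydroxyphenyl)ethanone | CC(=O)c1c(O)cc(O)cc1O | starting material
2 | 4-methoxybenzyl chloride | COc1ccc(CCl)cc1 | starting material
3 | 1-[2-hydroxy-4,6-bis(4-methoxybenzyloxy)phenyl]ethanone | CC(=O)c1c(O)cc(OCc2ccc(OC)cc2)cc1OCc1ccc(OC)cc1 | intermediate
4 | 1-[2,4,6-tris(4-methoxybenzyloxy)phenyl]ethanone | CC(=O)c1c(OCc2ccc(OC)cc2)cc(OCc2ccc(OC)cc2)cc1OCc1ccc(OC)cc1 | intermediate
5 | 4,4,4-trifluoro-1-[2,4,6-tris(4-methoxybenzyloxy)phenyl]butane-1,3-dione | O=C(CC(=O)C(F)(F)F)c1c(OCc2ccc(OC)cc2)cc(OCc2ccc(OC)cc2)cc1OCc1ccc(OC)cc1 | intermediate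
6 | 2-diazo-1-[2,4,6-tris(4-methoxybenzyloxy)phenyl]ethanone | [N-]=[N+]=CC(=O)c1c(OCc2ccc(OC)cc2)cc(OCc2ccc(OC)cc2)cc1OCc1ccc(OC)cc1 | intermediate
7 | (2S)-5,7-bis(4-methoxybenzyloxy)-2-(4-methoxyphenyl)chroman-4-one | O=C1C[C@@H](c2ccc(OC)cc2)Oc2cc(OCc3ccc(OC)cc3)cc(OCc3ccc(OC)cc3)c12 | intermediate
8 | 1-(2,6-dihydroxy-4-methoxyphenyl)ethanone | CC(=O)c1c(O)cc(OC)cc1O | starting material
9 | 1-[4-methoxy-2,6-bis(4-methoxybenzyloxy)phenyl]ethanone | CC(=O)c1c(OCc2ccc(OC)cc2)cc(OC)cc1OCc1ccc(OC)cc1 | intermediate
10 | 4,4,4-trifluoro-1-[4-methoxy-2,6-bis(4-methoxybenzyloxy)phenyl]butane-1,3-dione | O=C(CC(=O)C(F)(F)F)c1c(OCc2ccc(OC)cc2)cc(OC)cc1OCc1ccc(OC)cc1 | intermediate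
11 | 2-diazo-1-[4-methoxy-2,6-bis(4-methoxybenzyloxy)phenyl]ethanone | [N-]=[N+]=CC(=O)c1c(OCc2ccc(OC)cc2)cc(OC)cc1OCc1ccc(OC)cc1 | intermediate
12 | (2S)-7-methoxy-5-(4-methoxybenzyloxy)-2-(4-methoxyphenyl)chroman-4-one | O=C1C[C@@H](c2ccc(OC)cc2)Oc2cc(OC)cc(OCc3ccc(OC)cc3)c12 | intermediate
13 | [(2S)-7-methoxy-5-(4-methoxybenzyloxy)-2-(4-methoxyphenyl)-2H-chromen-4-yl]oxy-di(propan-2-yl)silyl trifluoromethanesulfonate | CC(C)[Si](OC1=C[C@@H](c2ccc(OC)cc2)Oc2cc(OC)cc(OCc3ccc(OC)cc3)c12)(OS(=O)(=O)C(F)(F)F)C(C)C | intermediate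
14 | [(2S)-5,7-bis(4-methoxybenzyloxy)-2-(4-methoxyphenyl)-2H-chromen-4-yl]oxy-[(2S)-7-methoxy-5-(4-methoxybenzyloxy)-2-(4-methoxyphenyl)-2H-chromen-4-yl]oxy-di(propan-2-yl)silane | CC(C)[Si](OC1=C[C@@H](c2ccc(OC)cc2)Oc2cc(OC)cc(OCc3ccc(OC)cc3)c12)(OC1=C[C@@H](c2ccc(OC)cc2)Oc2cc(OCc3ccc(OC)cc3)cc(OCc3ccc(OC)cc3)c12)C(C)C | intermediate
15 | (2S,3R)-5,7-bis(4-methoxybenzyloxy)-3-[(2S,3R)-7-methoxy-5-(4-methoxybenzyloxy)-2-(4-methoxyphenyl)-4-oxochroman-3-yl]-2-(4-methoxyphenyl)chroman-4-one | COc1ccc([C@H]2Oc3cc(OCc4ccc(OC)cc4)cc(OCc4ccc(OC)cc4)c3C(=O)[C@@H]2[C@H]2C(=O)c3c(OCc4ccc(OC)cc4)cc(OC)cc3O[C@@H]2c2ccc(OC)cc2)cc1 | intermediate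
16 | Ruixianglangdusu B, (2S,3R)-5,7-dihydroxy-3-[(2S,3R)-5-hydroxy-7-methoxy-2-(4-methoxyphenyl)-4-oxochroman-3-yl]-2-(4-methoxyphenyl)chroman-4-one | COc1ccc([C@H]2Oc3cc(O)cc(O)c3C(=O)[C@@H]2[C@H]2C(=O)c3c(O)cc(OC)cc3O[C@@H]2c2ccc(OC)cc2)cc1 | target

**Step count and risks**

Total steps: 10. Longest linear sequence: 7 steps (steps 1, 2, 3, 4, 8, 9, 10); the branch of steps 5, 6, 7 joins at step 8.

Steps most likely to fail:

1. Step 4 (and in the same way step 7). The very reactive carbenoid, which has only an acyl substituent, may discriminate poorly between the two enantiotopic benzylic hydrogens, so that the ring closes with low enantiomeric purity. The fallback runs the ring closure without asymmetric induction and sorts the stereocentre afterwards. It sets out from 6: achiral Rh2(OAc)4 in CH2Cl2 should give, by the same C-2–C-3 insertion, racemic 5,7-bis(4-methoxybenzyloxy)-2-(4-methoxyphenyl)chroman-4-one F1. Kinetic resolution by asymmetric transfer hydrogenation (Noyori type; RuCl(p-cymene)[(R,R)-TsDPEN], HCO2H/Et3N; the antipodal ligand if the sense is the reverse) should then reduce the 2R ketone faster, to the cis alcohol (2R,4R)-5,7-bis(4-methoxybenzyloxy)-2-(4-methoxyphenyl)chroman-4-ol F2, which is separated. The unreacted 2S ketone is compound 7, where the route is rejoined.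

2. Step 9. The one-electron oxidant may also attack the 4-methoxyphenyl rings, or the enol ether radical cation may lose H-2 and aromatize to the flavone before the hindered C-3–C-3'' bond forms. The fallback replaces the oxidative coupling by a reductive radical one and sets out from 12 and 7. Bromination of 12 (PhNMe3Br3, propylene oxide, THF, 0 °C) should give the trans bromide (2R,3R)-3-bromo-7-methoxy-5-(4-methoxybenzyloxy)-2-(4-methoxyphenyl)chroman-4-one F3 (the descriptor at C-2 changes with the bromine, not the geometry). Silylation of 7 (TBSOTf, Et3N, CH2Cl2) should give tert-butyl-[(2S)-5,7-bis(4-methoxybenzyloxy)-2-(4-methoxyphenyl)-2H-chromen-4-yl]oxy-dimethylsilane F4. Visible-light photoredox coupling (fac-Ir(ppy)3, 2,6-lutidine, MeCN, blue light) reduces the C–Br bond to the C-3'' α-keto radical, which adds to F4 anti to its C-2 aryl group; oxidation and loss of silicon should give 15, where the route is rejoined.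

3. Step 8. The two enols may scramble at silicon to the symmetrical bis-enol ethers (which would lead to homodimers), or the hindered 5-alkoxy ketones may enolize incompletely. The fallback gives up the tether, uses a polar umpolung cross-coupling and sets out from 7 and 12. TMSOTf/Et3N should convert 7 into trimethyl-[(2S)-5,7-bis(4-methoxybenzyloxy)-2-(4-methoxyphenyl)-2H-chromen-4-yl]oxysilane F5 and 12 into trimethyl-[(2S)-7-methoxy-5-(4-methoxybenzyloxy)-2-(4-methoxyphenyl)-2H-chromen-4-yl]oxysilane F6. F5 is turned at −78 °C with PhI(OAc)2/BF3·OEt2 into its electrophilic enolonium species (hypervalent iodine), and F6 is then added as the nucleophile, each carbon reacting anti to its neighbouring C-2 aryl group. This should give 15 directly, so that steps 8 and 9 are both replaced and the route is rejoined at 15.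

**Further compounds**

F1 | step 4 | racemic 5,7-bis(4-methoxybenzyloxy)-2-(4-methoxyphenyl)chroman-4-one | O=C1CC(c2ccc(OC)cc2)Oc2cc(OCc3ccc(OC)cc3)cc(OCc3ccc(OC)cc3)c12
F2 | step 4 | (2R,4R)-5,7-bis(4-methoxybenzyloxy)-2-(4-methoxyphenyl)chroman-4-ol | O[C@@H]1C[C@H](c2ccc(OC)cc2)Oc2cc(OCc3ccc(OC)cc3)cc(OCc3ccc(OC)cc3)c12
F3 | step 9 | (2R,3R)-3-bromo-7-methoxy-5-(4-methoxybenzyloxy)-2-(4-methoxyphenyl)chroman-4-one | O=C1[C@H](Br)[C@@H](c2ccc(OC)cc2)Oc2cc(OC)cc(OCc3ccc(OC)cc3)c12
F4 | step 9 | tert-butyl-[(2S)-5,7-bis(4-methoxybenzyloxy)-2-(4-methoxyphenyl)-2H-chromen-4-yl]oxy-dimethylsilane | CC(C)(C)[Si](C)(C)OC1=C[C@@H](c2ccc(OC)cc2)Oc2cc(OCc3ccc(OC)cc3)cc(OCc3ccc(OC)cc3)c12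
F5 | step 8 | trimethyl-[(2S)-5,7-bis(4-methoxybenzyloxy)-2-(4-methoxyphenyl)-2H-chromen-4-yl]oxysilane | C[Si](C)(C)OC1=C[C@@H](c2ccc(OC)cc2)Oc2cc(OCc3ccc(OC)cc3)cc(OCc3ccc(OC)cc3)c12
F6 | step 8 | trimethyl-[(2S)-7-methoxy-5-(4-methoxybenzyloxy)-2-(4-methoxyphenyl)-2H-chromen-4-yl]oxysilane | C[Si](C)(C)OC1=C[C@@H](c2ccc(OC)cc2)Oc2cc(OC)cc(OCc3ccc(OC)cc3)c12
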